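Which flask, cedar or larch, ends with the higher excess of left-handed product is a dispute between two chemists reading the same three runs.

| setting | Thursday's | Sunday's | Monday's | cedar | larch |
|---|---|---|---|---|---|
| left-handed substrate | 20 mM | 20 mM | 20 mM | 20 mM | 20 mM |
| right-handed substrate | 20 mM | 20 mM | 20 mM | 20 mM | 20 mM |
| coupling partner | 30 mM (fed, over 5.0 min) | 30 mM (fed, over 5.0 min) | 30 mM (fed, over 5.0 min) | 30.0 mM (fed, over 5.0 min) | 30.0 mM (fed, over 5.0 min) |
| free catalyst | 74 µM | 150 µM | 160 µM | 100 µM | 200 µM |
| impurity | 21 µM | 21 µM | 21 µM | 21 µM | 21 µM |
| remark | run made earlier | run made earlier | run made earlier |  |  |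
| time |  |  |  | 8.0 min | 8.0 min |

| run | time / min | left-handed product / % | right-handed product / % | left-handed substrate / % |
|---|---|---|---|---|
| Thursday's | 0.500 | 0.7 | 0 | 49.6 |
| Thursday's | 1.33 | 1.8 | 0 | 48.5 |
| Thursday's | 2.50 | 2.5 | 0 | 47.8 |
| Thursday's | 4.00 | 7.0 | 0 | 43.6 |
| Thursday's | 6.00 | 14.4 | 0.2 | 38.0 |
| Sunday's | 0.500 | 0.4 | 0 | 49.3 |
| Sunday's | 1.33 | 2.4 | 0 | 47.7 |
| Sunday's | 2.50 | 6.8 | 0.1 | 42.5 |
| Sunday's | 4.00 | 16.5 | 0.8 | 35.4 |
| Sunday's | 6.00 | 23.4 | 0 | 25.7 |
| Monday's | 1.00 | 1.5 | 0 | 48.7 |
| Monday's | 2.50 | 10.5 | 0 | 43.0 |
| Monday's | 3.00 | 10.9 | 0 | 39.0 |
| Monday's | 5.00 | 20.4 | 0 | 30.0 |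
| Monday's | 6.00 | 24.7 | 0 | 25.0 |

(standard deviation of a reading: 1 percentage point)

- free catalyst is single-handed; left-handed substrate and right-handed substrate are mirror images of each other, charged as a racemate, each of them at the stated concentration
- the analysis behind the earlier runs scatters by 1 percentage point, standard deviation
- an excess is the difference of the two amounts in percent of their sum
- an excess is below zero if the other one leads

- the flask that ends with the higher excess of left-handed product over right-handed product in the product, or "neither" when 2 percentage points or less lies between them (cedar / larch / neither)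
- excess of left-handed product over right-handed product in the product at the end, cedar
- excess of left-handed product over right-handed product in the product at the end, larch

The first chemist holds that an excess belongs to the catalyst, one ratio of two rates at any conversion, so twice the catalyst leaves it unmoved. The second holds that the ratio drifts, since the left-handed substrate thins while the right-handed one loses little, and the flask that goes further ends lower.

Both start from the summed readings, 1.10% of right-handed product against 144% of left-handed. That reads as a ratio of 0.00764, taken as the starting ratio of the two rates (the inverse of the selectivity factor), and one standard deviation of the sum lifts it to 0.0346.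

The second chemist's own reckoning goes in two rounds. The logarithmic loss of left-handed substrate by 6.00 min, per unit of catalyst above the impurity, averages 5.11 mM⁻¹. Partner exposure grows as charge times time less half the dosing, so the loss stretches by a factor of 1.57 up to 8.0 min, leaving 53.0% of its own charge in cedar and 23.8% in larch. Putting that consumed partner back into the last stretch gives an estimate of 57.0% for cedar and 31.0% for larch.

The thinning factor, the logarithmic loss divided by the fractional loss, says how far the product ratio over a run stands above its starting ratio, as long as the right-handed substrate stays near its charge. It is 1.31 for cedar and 1.70 for larch. At the central ratio the excesses lie 0.58 percentage points apart, but at the lifted ratio 2.4 points, and on that edge the second chemist names cedar.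

The forecast names the first chemist's outcome, neither, with 99% for cedar and 98.5% for larch, noting that “Right-handed product stays essentially zero at every point”.

The simulation gives neither, with 96.0% for cedar and 95.0% for larch.

    coupling partner ⇌ dormant form (K = 0.380, k = 5.80 × 10⁻⁴ s⁻¹)
    coupling partner + free catalyst + left-handed substrate → free catalyst + left-handed product (k = 1400 M⁻² s⁻¹)
    free catalyst + impurity → spent catalyst (k = 3700 M⁻¹ s⁻¹)
    coupling partner + free catalyst + right-handed substrate → free catalyst + right-handed product (k = 22.0 M⁻² s⁻¹)
    2 coupling partner → self-condensation product (k = 0.0950 M⁻¹ s⁻¹)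

The ratio of the two rate constants, 0.0157, with the thinning factor 1.31 gives cedar 96.0%. The second chemist's view gets its region in the long runs: at 80.0 min cedar stands at 94.7% and larch at 92.1%, 2.6 points apart, more than the margin. A neighbouring flask like cedar but with 0.060 mM of free catalyst keeps 74% of its left-handed substrate, so its factor is 1.16, which gives 96.4%, and the simulation gives 96.4%.

(The readings were computed for an exercise.)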